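## The problem

Target 23 is an open-chain dibenzylbutane with no ring fused or bridged to another. A four-carbon chain C9–C8–C8'–C9' carries a benzoate on each terminal oxygen. C8 holds ring A (3-hydroxy-4-methoxyphenyl) through C7, and C8' holds ring B (4-hydroxy-3-methoxyphenyl) through C7'. The two halves differ only in which arene oxygen is methylated, so the two benzyl groups must be introduced separately and in a fixed order.

C8 and C8' are adjacent CH stereocentres, both R. In the open chain neither can direct the other. Inside a γ-butyrolactone (C9'(=O)–C8'–C8–C9–O) a substituent on C8 sends an electrophile at C8' to the opposite face, and this trans relation corresponds to (8R,8'R). C8 must therefore be set by a catalyst; C8' can then follow from it.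

The two primary benzoates will not survive hydride, alkoxide, strong amide bases or saponification, so they must be installed after the last such step. The phenols need a mask that can be removed without touching the benzoates, and this points to benzyl ethers and a final hydrogenolysis.

The feature that allows the key step is the substitution pattern of ring B: C1' carries C7', C3' carries methoxy and C4' carries oxygen. This is the pattern expected when C6 of a 3-alkoxy-2-pyrone (bearing the chain) and its C3 (bearing oxygen) are bridged by the two carbons of a ketene acetal, followed by loss of CO2 and methanol. Because this ring construction leaves no stereocentre behind and runs without acid, base or reductant, it can be placed late, with both stereocentres and both benzoates already present.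

## Retrosynthesis

**23 from 22.** The two phenolic O–benzyl bonds are cut. Benzyl is the only common phenol mask that can be removed (hydrogenolysis) without affecting two alkyl benzoates. Acyl groups could not be told apart from the benzoates, and a methyl ether would need reagents that also attack the existing methoxy groups. The forward step requires that no alkene, alkyne or pyrone remains, so ring B must be complete at this stage.

**22 from 18 and 19.** The bonds C1'–C2' and C3'–C4' of ring B are cut, leaving the 3-(benzyloxy)-6-alkyl-2-pyrone 18 and the ketene acetal 19.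
- Mapping: pyrone C6 becomes C1', the CH2 of 19 becomes C2', the acetal carbon becomes C3' and keeps one methoxy, pyrone C3 becomes C4', and pyrone C4 and C5 become C5' and C6'.
- Competing cut: cutting C7'–C8' and alkylating with a vanillyl halide is shorter. It is kept as the fallback.
- Reasons for the ring-forming cut: the methoxy/benzyloxy pattern is written by the polarity of the two partners and needs no pre-formed arene. It makes alkyne 10 a branch point from which ring B variants could be grown. It tolerates both benzoates and cannot disturb C8 or C8'.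
- Simplification: a trisubstituted benzene is reduced to a lactone and a two-carbon unit.
- Demand on the forward reaction: a regioselective [4+2] addition to a diene that is more electron-rich than the pyrones normally used, followed by loss of CO2 and methanol.

**18 from 16 (through 17).** The lactone bond O1–C6 of the pyrone is cut, giving a 2-en-4-ynoic acid whose carboxyl and alkynyl groups are cis. Closure must be 6-endo and not 5-exo. The acid is carried as its tert-butyl ester 16, because an ester that needs saponification could not be cleaved beside two benzoates.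

**16 from 10 and 15.** The sp2–sp bond (future pyrone C4–C5) is cut. This gives terminal alkyne 10, which holds both stereocentres and both benzoates, and the three-carbon enol triflate 15. In 15 the sulfonate must be cis to the ester. Because benzyloxy outranks the carboxyl carbon, this is the E isomer; the Z isomer would hold the leaving group trans to the ester and could never lactonise. The coupling must retain alkene geometry.

**15 from 14, 13, 11 and 12.** The enol triflate comes from the enol of the α-formyl ester 14. A metal bridging the enolate oxygen and the ester carbonyl should place the sulfonate on the ester side. 14 is the formylation product of the benzyloxyacetate 13, which is the ether of 11 and 12. This is a three-step branch from cheap materials.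

**10 from 9 and 8.** The two benzoate C–O bonds are cut, then the lactone is restored from the diol. Lactone 8 is reduced before the benzoates are installed, so no benzoate ever meets hydride.

**8 from 6 and 7.** The bond C7'–C8' is cut. Alkylation of the enolate of the β-benzyl lactone 6 with 7 should take place anti to the ring A benzyl group and set C8' from C8. The three carbons of 7 become C7', C1' and C6'. A small, linear electrophile favours clean trans alkylation.

**6 from 4, 3, 1 and 2.** The lactone is the reduced, cyclised form of the half-ester 4. C8 is traced to asymmetric hydrogenation of the alkylidenesuccinate 3, a substrate class for which this reaction is well established. 3 is the condensation product of aldehyde 1 and diester 2, which forms the C7–C8 bond.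

## Roads not taken

**Alternative 1:** Both stereocentres are traced to a dimethyl 2,3-diaroylsuccinate A2 in which C8 and C8' epimerise freely.
- Forward key step: RuCl(p-cymene)[(S,S)-TsDPEN] (divalent ruthenium) with formic acid and triethylamine would reduce both aryl ketones under dynamic kinetic resolution. Each new hydroxyl would close a lactone on the remote ester, giving the cis-fused dilactone A1 with C8 and C8' as in the target.
- Merits: one catalyst sets everything from stereochemically labile material. The rigid bicycle should be easy to purify. Both arenes are bought, not built. Transfer hydrogenation of α-substituted β-keto esters with dynamic resolution is a better-established reaction type than the pyrone cycloaddition chosen here.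
- Weak points: A2 requires two different aroylacetate units to be joined head to head, which is statistical unless done stepwise. Four stereocentres are made and two are then destroyed. The benzylic C7–O and C7'–O bonds must be hydrogenolysed, which also removes the benzyl ethers. The carboxyl groups would then have to be reduced and the primary alcohols benzoylated beside two free phenols, which calls for a second round of phenol protection.
- Comparison: the alternative is better in the precedent for its key step and in convergence. The chosen plan offers stereocontrol from two reaction classes with a long record on exactly these substrates, and an end game of a single hydrogenolysis.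

**Alternative 2:** Here ring A is the ring that is grown. Two of its C–C bonds are cut to 3-methoxyfuran A5 and the terminal ynone A4, which already holds C8, C8' and ring B.
- Forward key step: a thermal [4+2] cycloaddition, then opening of the oxygen bridge, would give the phenolic aryl ketone A3.
- Merits: an electron-rich furan and an electron-poor ynone are a matched pair, which the 3-alkoxypyrone and ketene acetal of the chosen plan are not. Both the orientation of the addition and the methoxy-assisted bridge opening favour the 3-hydroxy-4-methoxy pattern. The phenol arrives free.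
- Weak points: C7 arrives as a ketone directly beside C8. C8 can then epimerise through the enol during a hot cycloaddition and an acid-assisted aromatisation, and the silyloxymethyl group on C8 can be lost by β-elimination from A4. After the key step the ketone must be taken down to CH2 and the silyl ethers exchanged for benzoates while a free phenol competes for the acylating agent.
- Comparison: the chosen plan gives up the better electronic match. In return, the new ring is attached through a CH2 already at the right oxidation level, no stereocentre sits next to a carbonyl after step 5, and only one step follows the key step.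

**Alternative 3:** The bonds C8–C9 and C8'–C9' are cut, leading to the (E)-1,4-diarylbut-2-ene A7.
- Forward key step: Pd(OCOCF3)2 (divalent palladium) with a chiral bis(oxazoline), p-benzoquinone, carbon monoxide and methanol would add two methoxycarbonyl groups syn across the alkene to give the (2R,3R)-succinate A6. Reduction, benzoylation and hydrogenolysis would finish the synthesis.
- Merits: this is the shortest route by a wide margin. Syn addition to an (E)-alkene gives the required relative configuration automatically.
- Weak points: enantioselective bis-alkoxycarbonylation has its record with terminal and aryl-conjugated alkenes, not with an internal 1,2-dialkyl alkene. A palladium hydride could move the double bond of A7 into conjugation with either arene. An unsymmetrical (E)-selective synthesis of A7 is itself statistical if done by cross-metathesis.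
- Comparison: if the key step delivered high enantioselectivity, this road would clearly be better in step count. In the chosen plan the unprecedented step cannot affect stereochemistry, and a classical alkylation can rejoin the route at 22 if that step fails.

Key step: step 12

Assumptions:
- 3-(Benzyloxy)-4-methoxybenzaldehyde (O-benzylisovanillin, 1) is treated as a purchasable compound; it is otherwise one benzylation away from isovanillin.
- Locants C7–C9 belong to the ring A half, C7'–C9' to the ring B half, and C1'–C6' to ring B.

## Route

Step 1
Reactants: 1 3-(benzyloxy)-4-methoxybenzaldehyde; 2 dimethyl succinate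
Product: 3 (3E)-4-[3-(benzyloxy)-4-methoxyphenyl]-3-(methoxycarbonyl)but-3-enoic acid
Conditions: NaOMe, MeOH, reflux; then aq. HCl
Reagents that add atoms: none
Why: Stobbe condensation; the aldol adduct lactonises and the lactone opens by elimination, so exactly one ester ends as the carboxylate and the aryl group should end trans to the remaining ester (E).

Step 2
Reactants: 3 (3E)-4-[3-(benzyloxy)-4-methoxyphenyl]-3-(methoxycarbonyl)but-3-enoic acid
Product: 4 (3R)-4-[3-(benzyloxy)-4-methoxyphenyl]-3-(methoxycarbonyl)butanoic acid
Conditions: H2 (5 atm), [Rh(cod)Cl]2 (0.5 mol%), (S,S)-MOD-DIOP (1.1 mol%), Et3N (0.1 equiv), MeOH, 30 °C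
Reagents that add atoms: none
Why: Rhodium-catalysed asymmetric hydrogenation of an itaconate-type half-ester; carboxylate and alkene chelate monovalent rhodium and the chiral bisphosphine selects the alkene face, setting C8 as R (the ligand enantiomer is the one expected to give the R acid for this ligand class; its mirror image is used if the sense proves opposite). The aryl benzyl ether is inert to the homogeneous catalyst.

Step 3
Reactants: 4 (3R)-4-[3-(benzyloxy)-4-methoxyphenyl]-3-(methoxycarbonyl)butanoic acid
Product: 6 (4R)-4-[3-(benzyloxy)-4-methoxybenzyl]dihydrofuran-2(3H)-one, via hydroxy acid 5 (not isolated)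
Conditions: KOH (1.0 equiv), EtOH; Ca(BH4)2 (from CaCl2 and NaBH4), EtOH, −10 °C to rt; then 3 M HCl, rt
Reagents that add atoms: none
Why: Chemoselective borohydride reduction; Ca(BH4)2 reduces the methyl ester while the potassium carboxylate is inert, and acidification closes the γ-lactone from hydroxy acid 5. Reduction under these weakly basic conditions should outpace enolisation at C8.

Step 4
Reactants: 6 (4R)-4-[3-(benzyloxy)-4-methoxybenzyl]dihydrofuran-2(3H)-one; 7 propargyl bromide
Product: 8 (3R,4R)-4-[3-(benzyloxy)-4-methoxybenzyl]-3-(prop-2-yn-1-yl)dihydrofuran-2(3H)-one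
Conditions: LiN(SiMe3)2, THF, −78 °C; then 7, DMPU, −78 to −30 °C
Reagents that add atoms: none
Why: Alkylation of a lactone lithium enolate; the electrophile should approach anti to the benzyl group on the neighbouring ring carbon, so C8' is set trans to C8 (3R,4R) by substrate control.

Step 5
Reactants: 8 (3R,4R)-4-[3-(benzyloxy)-4-methoxybenzyl]-3-(prop-2-yn-1-yl)dihydrofuran-2(3H)-one
Product: 9 (2R,3R)-2-[3-(benzyloxy)-4-methoxybenzyl]-3-(prop-2-yn-1-yl)butane-1,4-diol
Conditions: LiAlH4, THF, 0 °C; aq. NaOH work-up
Reagents that add atoms: none
Why: Hydride reduction of a lactone to the 1,4-diol; the isolated terminal alkyne and the aryl ethers are not reduced at 0 °C. This is the last hydride step and precedes the benzoates.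

Step 6
Reactants: 9 (2R,3R)-2-[3-(benzyloxy)-4-methoxybenzyl]-3-(prop-2-yn-1-yl)butane-1,4-diol
Product: 10 (2R,3R)-2-[3-(benzyloxy)-4-methoxybenzyl]-3-(prop-2-yn-1-yl)butane-1,4-diyl dibenzoate
Conditions: BzCl (2.4 equiv), pyridine, DMAP (cat.), CH2Cl2, 0 °C to rt
Reagents that add atoms: benzoyl chloride, O=C(Cl)c1ccccc1
Why: Nucleophilic-catalysed acylation of two unhindered primary alcohols; nothing else in 9 is acylated.

Step 7
Reactants: 11 tert-butyl bromoacetate; 12 benzyl alcohol
Product: 13 tert-butyl 2-(benzyloxy)acetate
Conditions: NaH, THF, 0 °C; then 11, Bu4NI (cat.), 0 °C to rt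
Reagents that add atoms: none
Why: Williamson ether synthesis; the tert-butyl ester resists attack by the alkoxide, so only bromide is displaced.

Step 8
Reactants: 13 tert-butyl 2-(benzyloxy)acetate
Product: 14 tert-butyl (2E)-2-(benzyloxy)-3-hydroxyprop-2-enoate (enol form of tert-butyl 2-(benzyloxy)-3-oxopropanoate)
Conditions: NaH, HCO2Et, THF (cat. EtOH), 0 °C to rt; then cold 1 M HCl
Reagents that add atoms: ethyl formate, CCOC=O
Why: Crossed Claisen condensation (formylation); the formate has no α-hydrogen and the equilibrium is pulled over by formation of the stabilised sodium enolate of the formyl ester.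

Step 9
Reactants: 14 tert-butyl (2E)-2-(benzyloxy)-3-hydroxyprop-2-enoate
Product: 15 tert-butyl (2E)-2-(benzyloxy)-3-{[(trifluoromethyl)sulfonyl]oxy}prop-2-enoate
Conditions: Tf2O (1.5 equiv), saturated aq. LiOH, toluene, 5 °C
Reagents that add atoms: trifluoromethanesulfonic anhydride, O=S(=O)(OS(=O)(=O)C(F)(F)F)C(F)(F)F
Why: Chelation-controlled O-sulfonylation of a β-oxo ester enolate; lithium bridges the enolate oxygen and the ester carbonyl in a six-membered chelate, so the triflate should be placed cis to the ester, which is the E isomer because benzyloxy outranks the carboxyl carbon.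

Step 10
Reactants: 10 (2R,3R)-2-[3-(benzyloxy)-4-methoxybenzyl]-3-(prop-2-yn-1-yl)butane-1,4-diyl dibenzoate; 15 tert-butyl (2E)-2-(benzyloxy)-3-{[(trifluoromethyl)sulfonyl]oxy}prop-2-enoate
Product: 16 tert-butyl (2E,7R,8R)-7,8-bis[(benzoyloxy)methyl]-2-(benzyloxy)-9-[3-(benzyloxy)-4-methoxyphenyl]non-2-en-4-ynoate
Conditions: Pd(PPh3)2Cl2 (3 mol%), CuI (5 mol%), Et3N, THF (degassed), rt
Reagents that add atoms: none
Why: Sonogashira coupling; the β-sulfonyloxy acrylate should add readily to zerovalent palladium and couple with retention of alkene geometry, keeping the alkynyl group cis to the ester. A tertiary amine is used so that no amine adds to the acrylate, and the benzoates are inert.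

Step 11
Reactants: 16 tert-butyl (2E,7R,8R)-7,8-bis[(benzoyloxy)methyl]-2-(benzyloxy)-9-[3-(benzyloxy)-4-methoxyphenyl]non-2-en-4-ynoate
Product: 18 (2R,3R)-2-[3-(benzyloxy)-4-methoxybenzyl]-3-{[5-(benzyloxy)-6-oxo-6H-pyran-2-yl]methyl}butane-1,4-diyl dibenzoate (the 3-(benzyloxy)-6-alkyl-2H-pyran-2-one), via enynoic acid 17 (not isolated)
Conditions: TFA, CH2Cl2, 0 °C to rt; evaporate; then ZnBr2 (0.2 equiv), THF, rt
Reagents that add atoms: none
Why: Acidolysis of the tert-butyl ester (loss of isobutene) leaves benzoates and benzyl ethers intact and gives acid 17. ZnBr2-promoted lactonisation of cis-2-en-4-ynoic acids is known to close 6-endo-dig on the alkyl-bearing alkyne carbon, giving 6-alkyl-2-pyranones and not the 5-exo alkylidene butenolides.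

Step 12
Reactants: 18 (2R,3R)-2-[3-(benzyloxy)-4-methoxybenzyl]-3-{[5-(benzyloxy)-6-oxo-6H-pyran-2-yl]methyl}butane-1,4-diyl dibenzoate; 19 1,1-dimethoxyethene
Product: 22 (2R,3R)-2-[3-(benzyloxy)-4-methoxybenzyl]-3-[4-(benzyloxy)-3-methoxybenzyl]butane-1,4-diyl dibenzoate, via bridged lactone cycloadduct 20 (not isolated), via dimethoxycyclohexadiene 21 (not isolated)
Conditions: 19 (15 equiv), toluene (1 M in 18), 2,6-di-tert-butyl-4-methylphenol (cat.), base-washed sealed tube, 150 °C
Reagents that add atoms: none
Why: Proposed new method: the closest known reaction type is the inverse-electron-demand Diels–Alder reaction of 2-pyrones bearing an ester or halogen with ketene acetals, which gives anisoles after loss of CO2 and methanol; a pyrone with a donor at C3 and an alkyl group at C6 has not been shown in this role. The nucleophilic CH2 of 19 should bond to C6 of 18, the vinylogous acyl position with the largest LUMO coefficient, while the acetal carbon bonds to C3, probably through an asynchronous polar transition state. This [4+2] closure gives the 2-oxabicyclo[2.2.2]octenone 20; its two bridgehead stereocentres form as a mixture and are erased again, so no stereocontrol is needed. Retro-[4+2] loss of CO2 from 20 gives the 5,5-dimethoxycyclohexa-1,3-diene 21, and 1,2-elimination of methanol completes ring B as a benzene ring, so the six-membered carbocycle is closed by cycloaddition and aromatised by two eliminations. The only selectivity required is regiochemical: methoxy at C3' and benzyloxy at C4' follow from pairing the electrophilic C6 with the nucleophilic CH2, whereas the reverse orientation would join the two donor-substituted termini. C8 and C8' lie two and three bonds from the diene and carry no acidic hydrogen, so they should pass unchanged. Because the 3-alkoxy group raises the LUMO of the diene, a large excess of 19 at high concentration and temperature is used.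

Step 13
Reactants: 22 (2R,3R)-2-[3-(benzyloxy)-4-methoxybenzyl]-3-[4-(benzyloxy)-3-methoxybenzyl]butane-1,4-diyl dibenzoate
Product: 23 (2R,3R)-2-(3-hydroxy-4-methoxybenzyl)-3-(4-hydroxy-3-methoxybenzyl)butane-1,4-diyl dibenzoate (CNP0306197.1)
Conditions: H2 (1 atm), 10% Pd/C, EtOAc–EtOH, rt
Reagents that add atoms: none
Why: Hydrogenolysis of two aryl benzyl ethers; alkyl benzoates and the benzylic C–C bonds are inert, and no stereocentre is touched.

## Compound list

1 | 3-(benzyloxy)-4-methoxybenzaldehyde | COc1ccc(C=O)cc1OCc1ccccc1 | starting material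
2 | dimethyl succinate | COC(=O)CCC(=O)OC | starting material
3 | (3E)-4-[3-(benzyloxy)-4-methoxyphenyl]-3-(methoxycarbonyl)but-3-enoic acid | COC(=O)/C(CC(=O)O)=C/c1ccc(OC)c(OCc2ccccc2)c1 | intermediate
4 | (3R)-4-[3-(benzyloxy)-4-methoxyphenyl]-3-(methoxycarbonyl)butanoic acid | COC(=O)[C@@H](CC(=O)O)Cc1ccc(OC)c(OCc2ccccc2)c1 | intermediate
5 | (3R)-4-[3-(benzyloxy)-4-methoxyphenyl]-3-(hydroxymethyl)butanoic acid | OC(=O)C[C@H](CO)Cc1ccc(OC)c(OCc2ccccc2)c1 | intermediate (not isolated)
6 | (4R)-4-[3-(benzyloxy)-4-methoxybenzyl]dihydrofuran-2(3H)-one | O=C1C[C@@H](Cc2ccc(OC)c(OCc3ccccc3)c2)CO1 | intermediate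
7 | propargyl bromide (3-bromoprop-1-yne) | BrCC#C | starting material
8 | (3R,4R)-4-[3-(benzyloxy)-4-methoxybenzyl]-3-(prop-2-yn-1-yl)dihydrofuran-2(3H)-one | O=C1[C@H](CC#C)[C@@H](Cc2ccc(OC)c(OCc3ccccc3)c2)CO1 | intermediate
9 | (2R,3R)-2-[3-(benzyloxy)-4-methoxybenzyl]-3-(prop-2-yn-1-yl)butane-1,4-diol | OC[C@H](CC#C)[C@@H](Cc1ccc(OC)c(OCc2ccccc2)c1)CO | intermediate
10 | (2R,3R)-2-[3-(benzyloxy)-4-methoxybenzyl]-3-(prop-2-yn-1-yl)butane-1,4-diyl dibenzoate | O=C(OC[C@H](CC#C)[C@@H](Cc1ccc(OC)c(OCc2ccccc2)c1)COC(=O)c1ccccc1)c1ccccc1 | intermediate
11 | tert-butyl bromoacetate | CC(C)(C)OC(=O)CBr | starting material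
12 | benzyl alcohol | OCc1ccccc1 | starting material
13 | tert-butyl 2-(benzyloxy)acetate | CC(C)(C)OC(=O)COCc1ccccc1 | intermediate
14 | tert-butyl (2E)-2-(benzyloxy)-3-hydroxyprop-2-enoate (enol of the α-formyl ester) | O/C=C(\C(=O)OC(C)(C)C)OCc1ccccc1 | intermediate
15 | tert-butyl (2E)-2-(benzyloxy)-3-{[(trifluoromethyl)sulfonyl]oxy}prop-2-enoate | CC(C)(C)OC(=O)/C(OCc1ccccc1)=C\OS(=O)(=O)C(F)(F)F | intermediate
16 | tert-butyl (2E,7R,8R)-7,8-bis[(benzoyloxy)methyl]-2-(benzyloxy)-9-[3-(benzyloxy)-4-methoxyphenyl]non-2-en-4-ynoate | CC(C)(C)OC(=O)/C(OCc1ccccc1)=C\C#CC[C@@H](COC(=O)c1ccccc1)[C@H](COC(=O)c1ccccc1)Cc1ccc(OC)c(OCc2ccccc2)c1 | intermediate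
17 | (2E,7R,8R)-7,8-bis[(benzoyloxy)methyl]-2-(benzyloxy)-9-[3-(benzyloxy)-4-methoxyphenyl]non-2-en-4-ynoic acid | OC(=O)/C(OCc1ccccc1)=C\C#CC[C@@H](COC(=O)c1ccccc1)[C@H](COC(=O)c1ccccc1)Cc1ccc(OC)c(OCc2ccccc2)c1 | intermediate (not isolated)
18 | (2R,3R)-2-[3-(benzyloxy)-4-methoxybenzyl]-3-{[5-(benzyloxy)-6-oxo-6H-pyran-2-yl]methyl}butane-1,4-diyl dibenzoate | COc1ccc(C[C@@H](COC(=O)c2ccccc2)[C@H](COC(=O)c2ccccc2)CC2=CC=C(OCc3ccccc3)C(=O)O2)cc1OCc1ccccc1 | intermediate (key-step precursor)
19 | 1,1-dimethoxyethene | C=C(OC)OC | starting material
20 | (2R,3R)-2-[3-(benzyloxy)-4-methoxybenzyl]-3-{[4-(benzyloxy)-5,5-dimethoxy-3-oxo-2-oxabicyclo[2.2.2]oct-7-en-1-yl]methyl}butane-1,4-diyl dibenzoate (both bridgehead diastereomers) | COc1ccc(C[C@@H](COC(=O)c2ccccc2)[C@H](COC(=O)c2ccccc2)CC23C=CC(OCc4ccccc4)(C(=O)O2)C(OC)(OC)C3)cc1OCc1ccccc1 | intermediate (not isolated)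
21 | (2R,3R)-2-[3-(benzyloxy)-4-methoxybenzyl]-3-{[4-(benzyloxy)-5,5-dimethoxycyclohexa-1,3-dien-1-yl]methyl}butane-1,4-diyl dibenzoate | COc1ccc(C[C@@H](COC(=O)c2ccccc2)[C@H](COC(=O)c2ccccc2)CC2=CC=C(OCc3ccccc3)C(OC)(OC)C2)cc1OCc1ccccc1 | intermediate (not isolated)
22 | (2R,3R)-2-[3-(benzyloxy)-4-methoxybenzyl]-3-[4-(benzyloxy)-3-methoxybenzyl]butane-1,4-diyl dibenzoate | COc1ccc(C[C@@H](COC(=O)c2ccccc2)[C@H](COC(=O)c2ccccc2)Cc2ccc(OCc3ccccc3)c(OC)c2)cc1OCc1ccccc1 | intermediate (key-step product)
23 | (2R,3R)-2-(3-hydroxy-4-methoxybenzyl)-3-(4-hydroxy-3-methoxybenzyl)butane-1,4-diyl dibenzoate | COc1ccc(C[C@@H](COC(=O)c2ccccc2)[C@H](COC(=O)c2ccccc2)Cc2ccc(O)c(OC)c2)cc1O | target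

## Step count and least certain steps

Total: 13 steps. Longest linear sequence: 10 steps (steps 1–6 and 10–13, from 1 to 23); steps 7–9 form a three-step branch that joins at step 10.

**Step 12 (key step).**
- Likely failure: the cycloaddition is too slow, because the 3-benzyloxy group raises the diene LUMO, so thermal oligomerisation of the ketene acetal or addition of the acetal to the lactone carbonyl with ring opening outruns it.
- Within the same disconnection, the same two bonds can be forced at 10–15 kbar near room temperature, where the ketene acetal is stable.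
- Fallback with known chemistry: this sets out from lactone 6 and abandons the ring construction. 4-(Benzyloxy)-3-methoxybenzyl bromide F1 is made from the commercial benzylic alcohol with PBr3. The lithium enolate of 6 is alkylated with it trans to the existing benzyl group, giving (3R,4R)-4-[3-(benzyloxy)-4-methoxybenzyl]-3-[4-(benzyloxy)-3-methoxybenzyl]dihydrofuran-2(3H)-one F2. Reduction with LiAlH4 gives (2R,3R)-2-[3-(benzyloxy)-4-methoxybenzyl]-3-[4-(benzyloxy)-3-methoxybenzyl]butane-1,4-diol F3, and benzoylation as in step 6 returns to the route at 22.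

**Step 9.**
- Likely failure: loss of geometric control in the O-sulfonylation if the lithium chelate is not maintained, which would place the triflate trans to the ester (an isomer that cannot lactonise after coupling). Hydroxide-induced deformylation of 14 is a second risk.
- Fallback: this avoids any acyclic alkene geometry and sets out from alkyne 10. Hydration catalysed by Ph3PAuNTf2 (monovalent gold) in wet dioxane gives the methyl ketone (2R,3R)-2-[3-(benzyloxy)-4-methoxybenzyl]-3-(2-oxopropyl)butane-1,4-diyl dibenzoate F4. Condensation with N,N-dimethylformamide dimethyl acetal at the methyl group gives the enaminone (2R,3R)-2-[3-(benzyloxy)-4-methoxybenzyl]-3-[(3E)-4-(dimethylamino)-2-oxobut-3-en-1-yl]butane-1,4-diyl dibenzoate F5. [4+2] Addition of benzyloxyketene (from benzyloxyacetyl chloride and Et3N) across the oxadiene, then loss of dimethylamine, returns to the route at pyrone 18.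

**Step 11.**
- Likely failure: competing 5-exo closure to an alkylidene butenolide, or alkylation of the electron-rich ring A by the tert-butyl cation during acidolysis.
- Fallback: this sets out from ester 16 and closes the ring with an electrophile in place of a Lewis acid. Iodolactonisation (I2, NaHCO3, MeCN), with loss of the tert-butyl group from the oxonium intermediate, should give the 5-iodopyrone (2R,3R)-2-[3-(benzyloxy)-4-methoxybenzyl]-3-{[5-(benzyloxy)-3-iodo-6-oxo-6H-pyran-2-yl]methyl}butane-1,4-diyl dibenzoate F6. Reductive removal of iodine with Pd(OAc)2 (divalent palladium precatalyst), PPh3, formic acid and Et3N returns to the route at 18.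

**Step 4.**
- Likely failure: proton transfer from the acetylenic C–H to the enolate, attack at the alkyne terminus to give an allene, or double alkylation, each of which lowers conversion and trans selectivity.
- Fallback: this sets out from lactone 6 and uses a masked alkyne. Alkylation with 3-bromo-1-(trimethylsilyl)prop-1-yne gives (3R,4R)-4-[3-(benzyloxy)-4-methoxybenzyl]-3-[3-(trimethylsilyl)prop-2-yn-1-yl]dihydrofuran-2(3H)-one F7. Desilylation with Bu4NF buffered with acetic acid returns to the route at 8.

## Further compounds

F1 | step 12 | 4-(benzyloxy)-3-methoxybenzyl bromide | COc1cc(CBr)ccc1OCc1ccccc1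
F2 | step 12 | (3R,4R)-4-[3-(benzyloxy)-4-methoxybenzyl]-3-[4-(benzyloxy)-3-methoxybenzyl]dihydrofuran-2(3H)-one | O=C1[C@H](Cc2ccc(OCc3ccccc3)c(OC)c2)[C@@H](Cc2ccc(OC)c(OCc3ccccc3)c2)CO1
F3 | step 12 | (2R,3R)-2-[3-(benzyloxy)-4-methoxybenzyl]-3-[4-(benzyloxy)-3-methoxybenzyl]butane-1,4-diol | OC[C@H](Cc1ccc(OCc2ccccc2)c(OC)c1)[C@@H](Cc1ccc(OC)c(OCc2ccccc2)c1)CO
F4 | step 9 | (2R,3R)-2-[3-(benzyloxy)-4-methoxybenzyl]-3-(2-oxopropyl)butane-1,4-diyl dibenzoate | CC(=O)C[C@@H](COC(=O)c1ccccc1)[C@H](COC(=O)c1ccccc1)Cc1ccc(OC)c(OCc2ccccc2)c1
F5 | step 9 | (2R,3R)-2-[3-(benzyloxy)-4-methoxybenzyl]-3-[(3E)-4-(dimethylamino)-2-oxobut-3-en-1-yl]butane-1,4-diyl dibenzoate | CN(C)/C=C/C(=O)C[C@@H](COC(=O)c1ccccc1)[C@H](COC(=O)c1ccccc1)Cc1ccc(OC)c(OCc2ccccc2)c1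
F6 | step 11 | (2R,3R)-2-[3-(benzyloxy)-4-methoxybenzyl]-3-{[5-(benzyloxy)-3-iodo-6-oxo-6H-pyran-2-yl]methyl}butane-1,4-diyl dibenzoate | COc1ccc(C[C@@H](COC(=O)c2ccccc2)[C@H](COC(=O)c2ccccc2)CC2=C(I)C=C(OCc3ccccc3)C(=O)O2)cc1OCc1ccccc1
F7 | step 4 | (3R,4R)-4-[3-(benzyloxy)-4-methoxybenzyl]-3-[3-(trimethylsilyl)prop-2-yn-1-yl]dihydrofuran-2(3H)-one | O=C1[C@H](CC#C[Si](C)(C)C)[C@@H](Cc2ccc(OC)c(OCc3ccccc3)c2)CO1
A1 | alternative 1 | cis-fused 4-[3-(benzyloxy)-4-methoxyphenyl]-8-[4-(benzyloxy)-3-methoxyphenyl]-3,7-dioxabicyclo[3.3.0]octane-2,6-dione, aryl groups exo | COc1ccc(cc1OCc1ccccc1)[C@H]1OC(=O)[C@H]2[C@@H]1C(=O)O[C@@H]2c1ccc(OCc2ccccc2)c(OC)c1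
A2 | alternative 1 | dimethyl 2-[3-(benzyloxy)-4-methoxybenzoyl]-3-[4-(benzyloxy)-3-methoxybenzoyl]succinate (epimerising mixture) | COC(=O)C(C(=O)c1ccc(OC)c(OCc2ccccc2)c1)C(C(=O)OC)C(=O)c1ccc(OCc2ccccc2)c(OC)c1
A3 | alternative 2 | (2R,3R)-4-[4-(benzyloxy)-3-methoxyphenyl]-2,3-bis{[(tert-butyldimethylsilyl)oxy]methyl}-1-(3-hydroxy-4-methoxyphenyl)butan-1-one | COc1ccc(C(=O)[C@@H](CO[Si](C)(C)C(C)(C)C)[C@H](CO[Si](C)(C)C(C)(C)C)Cc2ccc(OCc3ccccc3)c(OC)c2)cc1O
A4 | alternative 2 | (4R,5R)-6-[4-(benzyloxy)-3-methoxyphenyl]-4,5-bis{[(tert-butyldimethylsilyl)oxy]methyl}hex-1-yn-3-one | C#CC(=O)[C@@H](CO[Si](C)(C)C(C)(C)C)[C@H](CO[Si](C)(C)C(C)(C)C)Cc1ccc(OCc2ccccc2)c(OC)c1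
A5 | alternative 2 | 3-methoxyfuran | COc1ccoc1
A6 | alternative 3 | dimethyl (2R,3R)-2-[3-(benzyloxy)-4-methoxybenzyl]-3-[4-(benzyloxy)-3-methoxybenzyl]succinate | COc1ccc(C[C@@H](C(=O)OC)[C@H](C(=O)OC)Cc2ccc(OCc3ccccc3)c(OC)c2)cc1OCc1ccccc1
A7 | alternative 3 | (E)-1-[3-(benzyloxy)-4-methoxyphenyl]-4-[4-(benzyloxy)-3-methoxyphenyl]but-2-ene | COc1ccc(C/C=C/Cc2ccc(OCc3ccccc3)c(OC)c2)cc1OCc1ccccc1
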